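Ring B of the target is read as a masked Hagemann ester (drimane numbering): C6 (later the C6=C7 alkene CH) is a ketone whose two α-carbons are C5 and C7, while C10, C9 and C8 are the β-carbon, α-carbon and acetyl carbon of an alkylidene acetoacetate whose ester is C11 and whose methyl is C12. One acid-catalysed operation lets C5 add to C10 (closing ring A) and C7 condense with C8 (closing ring B), turning an open-chain keto alkylidene-acetoacetate into the trans-decalin enone with C5 and C10 set by the C3 pivaloyloxy centre. Enol triflate reduction, deconjugation, hydride reduction and Mitsunobu etherification with umbelliferone finish the route.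

Key step: step 8

Remark: drimane numbering is used for all compounds on the way (ring A = C1–C5, C10; ring B = C5–C10; C11 on C9; C12 on C8; C13 and C14 on C4; C15 on C10). Bicyclic names use the drimane skeleton only as a numbering frame; every stereodescriptor is given explicitly.
Remark: compounds 1, 2, 9 and 21 are assumed to be commercially available. The alkene geometry of 10 and 11 and the C9 configuration of 12–14 are left open on purpose, because these centres are sp3/sp2-interconverted later.

Step 1
Reactants: 1 2,2-dimethylpent-4-enal; 2 2-(2-bromoethyl)-2-methyl-1,3-dioxolane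
Product: 4 rac-4,4-dimethyl-1-(2-methyl-1,3-dioxolan-2-yl)hept-6-en-3-ol, via Grignard reagent 3 (not isolated)
Conditions: Mg, THF, 30 °C; then 1, 0 °C to rt; aq. NH4Cl
Reagents that add atoms: none
Why: Grignard addition to a non-enolisable α-quaternary aldehyde should give the secondary alcohol cleanly; the carbinol centre is formed racemic and is erased in step 2.

Step 2
Reactants: 4 rac-4,4-dimethyl-1-(2-methyl-1,3-dioxolan-2-yl)hept-6-en-3-ol
Product: 5 4,4-dimethyl-1-(2-methyl-1,3-dioxolan-2-yl)hept-6-en-3-one
Conditions: Dess–Martin periodinane, CH2Cl2, 0 °C to rt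
Reagents that add atoms: none
Why: Dess–Martin oxidation of the hindered secondary alcohol should give the ketone without touching the dioxolane or the terminal alkene, setting up a reagent-controlled reduction.

Step 3
Reactants: 5 4,4-dimethyl-1-(2-methyl-1,3-dioxolan-2-yl)hept-6-en-3-one
Product: 6 (3R)-4,4-dimethyl-1-(2-methyl-1,3-dioxolan-2-yl)hept-6-en-3-ol
Conditions: (S)-2-methyl-CBS-oxazaborolidine (0.2 equiv), catecholborane, toluene, −40 to −20 °C; aq. NaOH work-up
Reagents that add atoms: none
Why: Corey–Bakshi–Shibata reduction in which the tert-alkyl group is the large and the CH2CH2 chain the small substituent, so the (S)-catalyst should give the (3R)-alcohol (the analogue of (R)-1-phenylethanol from acetophenone); catecholborane is chosen because it does not hydroborate the terminal alkene at low temperature.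

Step 4
Reactants: 6 (3R)-4,4-dimethyl-1-(2-methyl-1,3-dioxolan-2-yl)hept-6-en-3-ol
Product: 7 (3R)-4,4-dimethyl-1-(2-methyl-1,3-dioxolan-2-yl)hept-6-en-3-yl pivalate
Conditions: pivaloyl chloride, DMAP, pyridine, 60 °C
Reagents that add atoms: pivaloyl chloride, CC(C)(C)C(=O)Cl
Why: DMAP-catalysed acylation; the pivalate has no α-hydrogen, should survive the acid of step 8 and the amide bases of steps 9 and 11, and is removed in the same operation as the ester reduction of step 12.

Step 5
Reactants: 7 (3R)-4,4-dimethyl-1-(2-methyl-1,3-dioxolan-2-yl)hept-6-en-3-yl pivalate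
Product: 8 (5R)-6,6-dimethyl-2-oxonon-8-en-5-yl pivalate
Conditions: PPTS (cat.), acetone/H2O, 50 °C
Reagents that add atoms: water, O
Why: mild acid-catalysed ketal hydrolysis should unveil the methyl ketone (future C10 and C15) and leave the hindered pivalate intact.

Step 6
Reactants: 8 (5R)-6,6-dimethyl-2-oxonon-8-en-5-yl pivalate; 9 methyl acetoacetate
Product: 10 methyl (6R)-2-acetyl-3,7,7-trimethyl-6-(pivaloyloxy)deca-2,9-dienoate (E/Z mixture)
Conditions: TiCl4, pyridine, THF, 0 °C to rt
Reagents that add atoms: none
Why: TiCl4/pyridine-mediated Knoevenagel condensation works with ketones, and only one ketone is present at this stage, so the alkylidene acetoacetate (C10=C9 carrying the C8/C12 acetyl and the C11 ester) should form chemoselectively; the alkene geometry is irrelevant because both carbons change hybridisation later.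

Step 7
Reactants: 10 methyl (6R)-2-acetyl-3,7,7-trimethyl-6-(pivaloyloxy)deca-2,9-dienoate
Product: 11 methyl (6R)-2-acetyl-3,7,7-trimethyl-9-oxo-6-(pivaloyloxy)dec-2-enoate
Conditions: PdCl2 (0.1 equiv), CuCl, O2 (1 atm), DMF/H2O, rt
Reagents that add atoms: water, O (carbonyl oxygen; O2 is the terminal oxidant)
Why: Wacker oxidation of the monosubstituted alkene should give the methyl ketone (C6, C7) by Markovnikov hydroxypalladation, while the tetrasubstituted electron-poor alkene does not bind palladium.

Step 8
Reactants: 11 methyl (6R)-2-acetyl-3,7,7-trimethyl-9-oxo-6-(pivaloyloxy)dec-2-enoate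
Product: 14 methyl (3R,5S,10R)-6-oxo-3-(pivaloyloxy)drim-7-en-11-oate (C9 epimers), via Michael adduct 12 (not isolated), via aldol adduct 13 (not isolated)
Conditions: TsOH·H2O (0.2 equiv), toluene, reflux, Dean–Stark trap
Reagents that add atoms: none
Why: Acid-catalysed enolisation of the C6 ketone toward C5 and attack of C5 on the protonated, tertiary-cation-like β-carbon C10 of the alkylidene acetoacetate (intramolecular Michael addition) should give 1,5-diketone 12, whose methyl-ketone enol (C7) then adds to the acetoacetate carbonyl C8 (aldol adduct 13) and loses water to the conjugated enone. The closest known reaction type is the acid-catalysed Robinson annulation, in particular the Michael/aldol sequence from a vinyl ketone and an acetoacetate that leads to Hagemann's ester, here run intramolecularly with donor and acceptor roles exchanged. Ring A closes by 6-exo-trig attack through a chair transition state and ring B by 6-(enolexo)-exo-trig aldol addition followed by dehydration. C5 and C10 are controlled by the C3 stereocentre: a chair with the pivaloyloxy group, the C5–C6 bond and the bulky C9 arm equatorial and the C15 methyl axial should place C15 cis to the pivaloyloxy group and H5 trans to C15, C5 remaining correctable by enolisation toward the trans-fused ketone, while C9 stays epimerisable and is erased in step 9. The step needs attack through C5 rather than C7, which ring size secures (six- against eight-membered), and ring-B closure by C7 on C8 rather than by C12 on C6, which the shielding of the C6 carbonyl between the quaternary carbons C4 and C10 and the known course of the analogous closure to Hagemann's ester should secure. Azeotropic removal of water keeps the acceptor from retro-Knoevenagel cleavage and makes the dehydration irreversible; a minor C5/C10 diastereomer, if formed, would be removed at this stage.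

Step 9
Reactants: 14 methyl (3R,5S,10R)-6-oxo-3-(pivaloyloxy)drim-7-en-11-oate
Product: 16 methyl (3R,5S,10R)-3-(pivaloyloxy)-6-(trifluoromethylsulfonyloxy)drima-6,8-dien-11-oate, via potassium trienolate 15 (not isolated)
Conditions: KN(SiMe3)2, THF, −78 to 0 °C; then PhNTf2, 0 °C; aq. NH4Cl
Reagents that add atoms: N-phenylbis(trifluoromethanesulfonimide), O=S(=O)(N(c1ccccc1)S(=O)(=O)C(F)(F)F)C(F)(F)F
Why: deprotonation at C9 (α to the ester and vinylogous to the ketone) should give the fully conjugated trienolate, and O-sulfonylation at the C6 oxygen gives the dienyl triflate (enol triflate formation), removing the uncontrolled C9 centre on purpose.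

Step 10
Reactants: 16 methyl (3R,5S,10R)-3-(pivaloyloxy)-6-(trifluoromethylsulfonyloxy)drima-6,8-dien-11-oate
Product: 17 methyl (3R,5S,10R)-3-(pivaloyloxy)drima-6,8-dien-11-oate
Conditions: Pd(OAc)2 (cat.), PPh3, HCO2H, n-Bu3N, DMF, 60 °C
Reagents that add atoms: none
Why: palladium-catalysed formate reduction of the dienyl triflate (oxidative addition, formate exchange, decarboxylation, reductive elimination) should replace the C6 oxygen by hydrogen and leave the C6=C7/C8=C9 dienoate.

Step 11
Reactants: 17 methyl (3R,5S,10R)-3-(pivaloyloxy)drima-6,8-dien-11-oate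
Product: 19 methyl (3R,5S,9R,10R)-3-(pivaloyloxy)drima-6,8(12)-dien-11-oate, via lithium dienolate 18 (not isolated)
Conditions: LiN(i-Pr)2 (commercial solution), THF/DMPU, −78 °C; then AcOH, −78 °C
Reagents that add atoms: none
Why: deconjugative protonation of an extended ester enolate: kinetic γ-deprotonation of the C12 methyl and kinetic α-protonation at C9 should move the double bond to C8=C12, the proton entering anti to the axial C15 methyl on C10 so that C11 ends cis to C15 (9R).

Step 12
Reactants: 19 methyl (3R,5S,9R,10R)-3-(pivaloyloxy)drima-6,8(12)-dien-11-oate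
Product: 20 (3R,5S,9R,10R)-drima-6,8(12)-diene-3,11-diol
Conditions: LiAlH4, THF, 0 °C to rt; aq. NaOH work-up
Reagents that add atoms: none
Why: hydride reduction should convert the methyl ester into the C11 primary alcohol and cleave the pivalate in the same operation, the diene being inert to LiAlH4 and no stereocentre being touched.

Step 13
Reactants: 20 (3R,5S,9R,10R)-drima-6,8(12)-diene-3,11-diol; 21 umbelliferone (7-hydroxy-2H-chromen-2-one)
Product: 22 7-{[(3R,5S,9R,10R)-3-hydroxydrima-6,8(12)-dien-11-yl]oxy}-2H-chromen-2-one (target CNP0259618.4)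
Conditions: PPh3, DIAD, THF, 0 °C to rt
Reagents that add atoms: none
Why: Mitsunobu etherification with the acidic phenol should take place at the primary C11 hydroxyl only, because the equatorial C3 hydroxyl next to the quaternary C4 is too hindered to be activated; no stereocentre is involved.

Compound list
1 | 2,2-dimethylpent-4-enal | C=CCC(C)(C)C=O | starting material
2 | 2-(2-bromoethyl)-2-methyl-1,3-dioxolane | CC1(CCBr)OCCO1 | starting material
3 | [2-(2-methyl-1,3-dioxolan-2-yl)ethyl]magnesium bromide | CC1(CC[Mg]Br)OCCO1 | intermediate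
4 | rac-4,4-dimethyl-1-(2-methyl-1,3-dioxolan-2-yl)hept-6-en-3-ol | C=CCC(C)(C)C(O)CCC1(C)OCCO1 | intermediate
5 | 4,4-dimethyl-1-(2-methyl-1,3-dioxolan-2-yl)hept-6-en-3-one | C=CCC(C)(C)C(=O)CCC1(C)OCCO1 | intermediate
6 | (3R)-4,4-dimethyl-1-(2-methyl-1,3-dioxolan-2-yl)hept-6-en-3-ol | C=CCC(C)(C)[C@H](O)CCC1(C)OCCO1 | intermediate
7 | (3R)-4,4-dimethyl-1-(2-methyl-1,3-dioxolan-2-yl)hept-6-en-3-yl pivalate | C=CCC(C)(C)[C@H](OC(=O)C(C)(C)C)CCC1(C)OCCO1 | intermediate
8 | (5R)-6,6-dimethyl-2-oxonon-8-en-5-yl pivalate | C=CCC(C)(C)[C@H](OC(=O)C(C)(C)C)CCC(C)=O | intermediate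
9 | methyl acetoacetate (methyl 3-oxobutanoate) | CC(=O)CC(=O)OC | starting material
10 | methyl (6R)-2-acetyl-3,7,7-trimethyl-6-(pivaloyloxy)deca-2,9-dienoate (E/Z mixture) | C=CCC(C)(C)[C@H](OC(=O)C(C)(C)C)CCC(C)=C(C(C)=O)C(=O)OC | intermediate
11 | methyl (6R)-2-acetyl-3,7,7-trimethyl-9-oxo-6-(pivaloyloxy)dec-2-enoate (E/Z mixture) | CC(=O)CC(C)(C)[C@H](OC(=O)C(C)(C)C)CCC(C)=C(C(C)=O)C(=O)OC | intermediate
12 | methyl 2-[(1R,2S,4R)-2-acetyl-1,3,3-trimethyl-4-(pivaloyloxy)cyclohexyl]-3-oxobutanoate (Michael adduct, side-chain epimers) | CC(=O)[C@@H]1C(C)(C)[C@H](OC(=O)C(C)(C)C)CC[C@@]1(C)C(C(C)=O)C(=O)OC | intermediate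
13 | methyl (3R,5S,10R)-8-hydroxy-6-oxo-3-(pivaloyloxy)driman-11-oate (aldol adduct, C8/C9 epimers) | CC1(O)CC(=O)[C@@H]2C(C)(C)[C@H](OC(=O)C(C)(C)C)CC[C@@]2(C)C1C(=O)OC | intermediate
14 | methyl (3R,5S,10R)-6-oxo-3-(pivaloyloxy)drim-7-en-11-oate (trans-fused, C15 cis to the pivaloyloxy group, C9 epimers) | CC1=CC(=O)[C@@H]2C(C)(C)[C@H](OC(=O)C(C)(C)C)CC[C@@]2(C)C1C(=O)OC | intermediate
15 | potassium trienolate of 14 (C6 enolate, C6=C7 and C8=C9) | [K+].CC=1C=C([O-])[C@@H]2C(C)(C)[C@H](OC(=O)C(C)(C)C)CC[C@@]2(C)C=1C(=O)OC | intermediate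
16 | methyl (3R,5S,10R)-3-(pivaloyloxy)-6-(trifluoromethylsulfonyloxy)drima-6,8-dien-11-oate | CC=1C=C(OS(=O)(=O)C(F)(F)F)[C@@H]2C(C)(C)[C@H](OC(=O)C(C)(C)C)CC[C@@]2(C)C=1C(=O)OC | intermediate
17 | methyl (3R,5S,10R)-3-(pivaloyloxy)drima-6,8-dien-11-oate | CC=1C=C[C@@H]2C(C)(C)[C@H](OC(=O)C(C)(C)C)CC[C@@]2(C)C=1C(=O)OC | intermediate
18 | lithium dienolate of 17 (C8=C12 and C9=C11 ester enolate) | [Li+].C=C1C=C[C@@H]2C(C)(C)[C@H](OC(=O)C(C)(C)C)CC[C@@]2(C)C1=C([O-])OC | intermediate
19 | methyl (3R,5S,9R,10R)-3-(pivaloyloxy)drima-6,8(12)-dien-11-oate | C=C1C=C[C@@H]2C(C)(C)[C@H](OC(=O)C(C)(C)C)CC[C@@]2(C)[C@@H]1C(=O)OC | intermediate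
20 | (3R,5S,9R,10R)-drima-6,8(12)-diene-3,11-diol | C=C1C=C[C@@H]2C(C)(C)[C@H](O)CC[C@@]2(C)[C@@H]1CO | intermediate
21 | umbelliferone (7-hydroxy-2H-chromen-2-one) | Oc1ccc2ccc(=O)oc2c1 | starting material
22 | 7-{[(1R,4aS,6R,8aR)-6-hydroxy-5,5,8a-trimethyl-2-methylidene-1,2,4a,5,6,7,8,8a-octahydronaphthalen-1-yl]methoxy}-2H-chromen-2-one (drimane numbering 3R,5S,9R,10R) | C=C1C=C[C@@H]2C(C)(C)[C@H](O)CC[C@@]2(C)[C@@H]1COc1ccc2ccc(=O)oc2c1 | target

Total step count: 13. Longest linear sequence: 13 steps (from 1 and 2 to 22; 9 and 21 enter as commercial reactants in steps 6 and 13).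

Steps most likely to fail

Step 8. The enol addition that makes the congested C5–C10 bond may stall while the acceptor deconjugates or is cleaved by retro-Knoevenagel reaction. Ring B may close in the wrong sense (C12 onto C6), and the facial selectivity at C10 exerted by the C3 pivaloyloxy group may be modest. The fallback makes the C5–C10 bond by a cycloaddition instead of an ionic addition and sets out from 11. Trimethyl orthoformate, MeOH and PPTS should convert only the unconjugated methyl ketone into the dimethyl ketal F1. Heating F1 in toluene with a trace of PPTS releases the methyl enol ether, whose more substituted isomer (C5=C6) is the only one able to reach the 1-oxadiene O=C8–C9=C10 of the alkylidene acetoacetate. Intramolecular inverse-electron-demand hetero-Diels–Alder addition (C5–C10 and O–C6 bonds) should then give the ring-A-fused methoxy-isochromene ketal F2. Aqueous acid opens F2 to diketone 12, and NaOMe in MeOH closes ring B by aldol condensation, so the fallback comes back to the route at 14.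

Step 11. The dienolate may be protonated at C12 (return to the conjugated ester) or from the wrong face of C9, or the base may remove H5 and scramble C5. The fallback delivers the C9 hydrogen as a hydride from palladium instead of as a proton and sets out from 17. LiN(i-Pr)2 and Me3SiCl at −78 °C should give the cross-conjugated silyl ketene acetal F3. N-Bromosuccinimide should brominate F3 at the vinylogous carbon C12 to give the 12-bromo-6,8-dienoate F4. Pd(PPh3)4 with HCO2H/Et3N then forms the C12–C8–C9 π-allyl complex on the face anti to C15 and transfers hydride to the more substituted terminus C9 (formate hydrogenolysis to the exocyclic alkene). The fallback comes back to the route at 19.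

Step 6. Condensation of the ketone with the β-keto ester may be sluggish and accompanied by self-condensation or double-bond migration of the product. The fallback builds the same unit by olefination and acylation and sets out from 8. Horner–Wadsworth–Emmons reaction with trimethyl phosphonoacetate and NaH should give the β,β-disubstituted enoate F5. γ-Deprotonation with LiN(i-Pr)2 (2 equiv) and α-C-acylation of the dienolate with acetyl chloride should give the β,γ-unsaturated α-acetyl ester F6. Et3N equilibrates F6 into conjugation, and the fallback comes back to the route at 10; residual F6 is tolerated because the acid of step 8 interconverts the isomers.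

Further compounds
F1 | step 8 | methyl (6R)-2-acetyl-9,9-dimethoxy-3,7,7-trimethyl-6-(pivaloyloxy)dec-2-enoate (dimethyl ketal of 11) | COC(C)(OC)CC(C)(C)[C@H](OC(=O)C(C)(C)C)CCC(C)=C(C(C)=O)C(=O)OC
F2 | step 8 | methyl 1-methoxy-1,3,4a,8,8-pentamethyl-7-(pivaloyloxy)-4a,5,6,7,8,8a-hexahydro-1H-isochromene-4-carboxylate (hetero-Diels–Alder adduct, ketal carbon unassigned) | COC(=O)C1=C(C)OC(C)(OC)[C@@H]2C(C)(C)[C@H](OC(=O)C(C)(C)C)CC[C@@]12C
F3 | step 11 | trimethylsilyl ketene acetal of 17 (C8=C12 and C9=C11) | C=C1C=C[C@@H]2C(C)(C)[C@H](OC(=O)C(C)(C)C)CC[C@@]2(C)C1=C(OC)O[Si](C)(C)C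
F4 | step 11 | methyl (3R,5S,10R)-12-bromo-3-(pivaloyloxy)drima-6,8-dien-11-oate | BrCC=1C=C[C@@H]2C(C)(C)[C@H](OC(=O)C(C)(C)C)CC[C@@]2(C)C=1C(=O)OC
F5 | step 6 | methyl (6R)-3,7,7-trimethyl-6-(pivaloyloxy)deca-2,9-dienoate (E/Z mixture) | C=CCC(C)(C)[C@H](OC(=O)C(C)(C)C)CCC(C)=CC(=O)OC
F6 | step 6 | methyl (6R)-2-acetyl-3,7,7-trimethyl-6-(pivaloyloxy)deca-3,9-dienoate | C=CCC(C)(C)[C@H](OC(=O)C(C)(C)C)CC=C(C)C(C(C)=O)C(=O)OC
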